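Everything rests on cutting the C2–C3 bond of the pyranone ring C. In the target, C2 is a lone CH between O1 and C3. It is a formyl-level carbon already bound to the ring A oxygen, so it maps onto the O–CH2–O carbon of an aryl methoxymethyl ether. A rhodium carbene generated at C3 should insert into a C–H bond of that methylene, forming C2–C3 and closing ring C as a 2-methoxyisoflavanone in one operation. Acid then expels methanol and removes the other MOM groups. The precursor is an α-diazo deoxybenzoin with the 4-methoxy-3-prenylphenyl group on the diazo carbon and a 2,4,6-tris(MOM)phenyl group on the carbonyl.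

Key step: step 6

Remark on the chemistry: the target has no stereocentre, and its only acyclic alkene carries two identical methyl groups. It is therefore achiral and no enantiomer has to be selected. The C2 and C3 centres created in step 6 are transient and become sp2 in step 7.

Abbreviations: MOM = CH2OCH3; prenyl = 3-methylbut-2-en-1-yl. Isoflavone numbering is used for ring atoms.

Step 1
Reactants: 1 phloroglucinol (anhydrous); 2 chloromethyl methyl ether
Product: 3 1,3,5-tris(methoxymethoxy)benzene
Conditions: NaH (3.6 equiv), 2 (3.6 equiv), DMF, 0 °C to rt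
Reagents that add atoms: chloromethyl methyl ether (2), COCCl
Why: Threefold Williamson-type O-alkylation of the sodium phenoxides with the hard, very reactive α-chloro ether should favour O- over C-alkylation and give the symmetrical tris-acetal.

Step 2
Reactants: 4 (3-bromo-4-methoxyphenyl)acetic acid
Product: 6 2-(3-bromo-4-methoxyphenyl)-N-methoxy-N-methylacetamide, via acyl imidazolide 5 (not isolated)
Conditions: CDI (1.1 equiv), CH2Cl2, rt; then MeNHOMe·HCl (1.2 equiv), rt
Reagents that add atoms: N,O-dimethylhydroxylamine hydrochloride, CNOC.Cl
Why: CDI activation to the acyl imidazolide followed by aminolysis (Weinreb amide formation) is mild, needs no added base and leaves the aryl bromide untouched.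

Step 3
Reactants: 6 2-(3-bromo-4-methoxyphenyl)-N-methoxy-N-methylacetamide; 7 prenylboronic acid pinacol ester
Product: 8 N-methoxy-2-[4-methoxy-3-(3-methylbut-2-en-1-yl)phenyl]-N-methylacetamide
Conditions: 7 (1.5 equiv), Pd-PEPPSI-IPent (2 mol %), K3PO4 (3 equiv), THF/H2O, 65 °C
Reagents that add atoms: prenylboronic acid pinacol ester (7), CC(C)=CCB1OC(C)(C)C(C)(C)O1
Why: Suzuki–Miyaura allyl–aryl cross-coupling in which the very bulky NHC ligand should steer reductive elimination to the unsubstituted allyl terminus, giving the linear prenyl arene rather than the 1,1-dimethylallyl isomer, while the phosphate base spares the Weinreb amide.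

Step 4
Reactants: 3 1,3,5-tris(methoxymethoxy)benzene; 8 N-methoxy-2-[4-methoxy-3-(3-methylbut-2-en-1-yl)phenyl]-N-methylacetamide
Product: 11 2-[4-methoxy-3-(3-methylbut-2-en-1-yl)phenyl]-1-[2,4,6-tris(methoxymethoxy)phenyl]ethan-1-one, via aryllithium 9 (not isolated), via tetrahedral lithium adduct 10 (not isolated)
Conditions: 3 (1.5 equiv), n-BuLi (1.4 equiv), THF, 0 °C, 1 h; then 8, −78 °C to 0 °C; sat. aq NH4Cl
Reagents that add atoms: none
Why: Directed ortho-metalation at the position flanked by two OMOM groups followed by a Weinreb ketone synthesis, in which the chelated adduct 10 blocks over-addition and a moderate excess of 9 at low temperature offsets competing enolisation of 8.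

Step 5
Reactants: 11 2-[4-methoxy-3-(3-methylbut-2-en-1-yl)phenyl]-1-[2,4,6-tris(methoxymethoxy)phenyl]ethan-1-one
Product: 12 2-diazo-2-[4-methoxy-3-(3-methylbut-2-en-1-yl)phenyl]-1-[2,4,6-tris(methoxymethoxy)phenyl]ethan-1-one
Conditions: p-ABSA (1.3 equiv), DBU (1.5 equiv), MeCN, 0 °C to rt, exclusion of light
Reagents that add atoms: 4-acetamidobenzenesulfonyl azide (p-ABSA), CC(=O)Nc1ccc(cc1)S(=O)(=O)N=[N+]=[N-]
Why: Regitz diazo transfer, in which DBU enolises the doubly activated (benzylic and α-keto) methylene and the enolate captures the sulfonyl azide, the triazenide collapsing to diazoketone and sulfonamide as is routine for benzyl aryl ketones.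

Step 6
Reactants: 12 2-diazo-2-[4-methoxy-3-(3-methylbut-2-en-1-yl)phenyl]-1-[2,4,6-tris(methoxymethoxy)phenyl]ethan-1-one
Product: 14 2-methoxy-3-[4-methoxy-3-(3-methylbut-2-en-1-yl)phenyl]-5,7-bis(methoxymethoxy)chroman-4-one (racemic cis/trans mixture), via rhodium carbene 13 (not isolated)
Conditions: Rh2(esp)2 (1 mol %), 4 Å MS, CH2Cl2, 25–40 °C, syringe-pump addition of 12 (final ca. 0.005 M)
Reagents that add atoms: none
Why: Proposed new method: the dirhodium catalyst should expel N2 from 12 to give the aryl-stabilised (donor/acceptor) carbene 13 at C3, which then engages one C–H bond of a neighbouring ArO–CH2–OMe carbon in a concerted but asynchronous three-centre insertion with hydride-transfer character, the developing positive charge being stabilised by both acetal oxygens while the C–O bonds stay intact. The closest known reaction types are the Rh(II)-catalysed 1,6 C–H insertion of 2-alkoxyaryl α-diazoketones next to the ether oxygen, which gives chroman-4-ones, and the insertion of donor/acceptor rhodium carbenes into acetal C–H bonds; a MOM methylene has not been shown as the C–H partner of such a chromanone closure. Ring C closes as a six-membered ring (C3–C4–C4a–C8a–O1–C2) through the single new bond C2–C3, and no five-membered C–H insertion can compete because the fifth atom from the carbene is O1 itself. C2 and C3 are formed as stereocentres without any controlling element (racemic cis/trans mixture, C3 also epimerisable), which is acceptable because both become sp2 in step 7. The step needs insertion to outrun capture of the carbene by an acetal oxygen (oxonium ylide and Stevens shift), Wolff rearrangement, O–H insertion of water and intermolecular attack on the prenyl alkene. The substrate and set-up answer this with a tempered aryl-substituted carbene, weakly nucleophilic aryl acetal oxygens, two equivalent ortho MOM groups held over C3 by the twisted 2,6-disubstituted aroyl unit, a prenyl group that is trisubstituted and geometrically out of intramolecular reach, a rhodium carboxylate rather than a copper catalyst, sieves, near-ambient temperature and slow addition at high dilution.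

Step 7
Reactants: 14 2-methoxy-3-[4-methoxy-3-(3-methylbut-2-en-1-yl)phenyl]-5,7-bis(methoxymethoxy)chroman-4-one
Product: 16 5,7-dihydroxy-3-[4-methoxy-3-(3-methylbut-2-en-1-yl)phenyl]-4H-chromen-4-one (target), via 5,7-bis(MOM) isoflavone 15 (not isolated)
Conditions: HCl (ca. 1 M in MeOH), THF co-solvent, 40 °C, stopped at full conversion
Reagents that add atoms: none
Why: Acid ionises the C2 acetal to an oxocarbenium ion that loses H-3 (E1-type β-elimination driven by formation of the conjugated 4-pyranone), and the same medium transacetalises both aryl MOM ethers, while the prenyl alkene has no ortho phenol available for chroman formation and should tolerate these mild conditions.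

Compound list
1 | phloroglucinol | Oc1cc(O)cc(O)c1 | starting material
2 | chloromethyl methyl ether | COCCl | starting material
3 | 1,3,5-tris(methoxymethoxy)benzene | COCOc1cc(OCOC)cc(OCOC)c1 | intermediate
4 | (3-bromo-4-methoxyphenyl)acetic acid | COc1ccc(CC(=O)O)cc1Br | starting material
5 | 2-(3-bromo-4-methoxyphenyl)-1-(imidazol-1-yl)ethan-1-one (acyl imidazolide, not isolated) | COc1ccc(CC(=O)n2ccnc2)cc1Br | intermediate
6 | 2-(3-bromo-4-methoxyphenyl)-N-methoxy-N-methylacetamide | COc1ccc(CC(=O)N(C)OC)cc1Br | intermediate
7 | prenylboronic acid pinacol ester | CC(C)=CCB1OC(C)(C)C(C)(C)O1 | starting material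
8 | N-methoxy-2-[4-methoxy-3-(3-methylbut-2-en-1-yl)phenyl]-N-methylacetamide | COc1ccc(CC(=O)N(C)OC)cc1CC=C(C)C | intermediate
9 | 2,4,6-tris(methoxymethoxy)phenyllithium (not isolated) | [Li]c1c(OCOC)cc(OCOC)cc1OCOC | intermediate
10 | lithium alkoxide of the tetrahedral adduct of 9 and 8 (racemic, not isolated) | [Li]OC(Cc1ccc(OC)c(CC=C(C)C)c1)(N(C)OC)c1c(OCOC)cc(OCOC)cc1OCOC | intermediate
11 | 2-[4-methoxy-3-(3-methylbut-2-en-1-yl)phenyl]-1-[2,4,6-tris(methoxymethoxy)phenyl]ethan-1-one | COCOc1cc(OCOC)c(C(=O)Cc2ccc(OC)c(CC=C(C)C)c2)c(OCOC)c1 | intermediate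
12 | 2-diazo-2-[4-methoxy-3-(3-methylbut-2-en-1-yl)phenyl]-1-[2,4,6-tris(methoxymethoxy)phenyl]ethan-1-one | [N-]=[N+]=C(c1ccc(OC)c(CC=C(C)C)c1)C(=O)c1c(OCOC)cc(OCOC)cc1OCOC | intermediate
13 | rhodium carbene at C3 (dirhodium tetracarboxylate unit abbreviated as [Rh], not isolated) | [Rh]=C(c1ccc(OC)c(CC=C(C)C)c1)C(=O)c1c(OCOC)cc(OCOC)cc1OCOC | intermediate
14 | 2-methoxy-3-[4-methoxy-3-(3-methylbut-2-en-1-yl)phenyl]-5,7-bis(methoxymethoxy)chroman-4-one (racemic cis/trans mixture, C2 and C3 deliberately undefined) | COC1Oc2cc(OCOC)cc(OCOC)c2C(=O)C1c1ccc(OC)c(CC=C(C)C)c1 | intermediate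
15 | 3-[4-methoxy-3-(3-methylbut-2-en-1-yl)phenyl]-5,7-bis(methoxymethoxy)-4H-chromen-4-one (not isolated) | COCOc1cc(OCOC)c2c(c1)occ(-c1ccc(OC)c(CC=C(C)C)c1)c2=O | intermediate
16 | 5,7-dihydroxy-4'-methoxy-3'-prenylisoflavone (achiral) | COc1ccc(-c2coc3cc(O)cc(O)c3c2=O)cc1CC=C(C)C | target

Total step count: 7
Longest linear sequence: 6 steps (4 to 6 to 8 to 11 to 12 to 14 to 16; step 1 is a one-step side branch)

Steps most likely to fail

1. Step 6 (new method).
- What may go wrong: an acetal oxygen may intercept the carbene before C–H insertion, after which a 1,2-shift would follow. The carbene may also be lost to Wolff rearrangement or to dimerisation.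
- Fallback (known chemistry): this sets out from ketone 11. Its activated methylene is condensed with N,N-dimethylformamide dimethyl acetal (toluene, 100 °C) to give the enaminone 3-(dimethylamino)-2-[4-methoxy-3-(3-methylbut-2-en-1-yl)phenyl]-1-[2,4,6-tris(methoxymethoxy)phenyl]prop-2-en-1-one F1 (alkene geometry irrelevant). Treatment with HCl in MeOH at 40 °C then removes the MOM groups. A freed ortho phenol adds to the vinylogous amide and expels dimethylamine. This is the established enaminone closure of chromones and isoflavones, and it rejoins the route at target 16.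

2. Step 4.
- What may go wrong: proton transfer from the benzylic α-methylene of 8 to aryllithium 9 may outpace carbonyl addition and stall conversion.
- Fallback: this sets out from 8, which is reduced with DIBAL-H (THF, −78 °C) to [4-methoxy-3-(3-methylbut-2-en-1-yl)phenyl]acetaldehyde F2. The much more electrophilic aldehyde is treated with 9 at −78 °C to give the racemic carbinol 2-[4-methoxy-3-(3-methylbut-2-en-1-yl)phenyl]-1-[2,4,6-tris(methoxymethoxy)phenyl]ethan-1-ol F3. Oxidation with Dess–Martin periodinane/NaHCO3 in CH2Cl2 rejoins the route at 11.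

3. Step 3.
- What may go wrong: the allyl transfer may lose regiocontrol, with bond formation at the dimethyl-substituted terminus. Protodeboronation may also consume the boronate.
- Fallback: this sets out from 6, which is coupled with the symmetrical donor allylboronic acid pinacol ester (PdCl2(dppf), K3PO4, THF/H2O, 65 °C). No regiochemical question exists for that donor, and the product is 2-(3-allyl-4-methoxyphenyl)-N-methoxy-N-methylacetamide F4. Olefin cross-metathesis with excess 2-methyl-2-butene (Grubbs second-generation catalyst, CH2Cl2, 40 °C) converts the allyl group into the prenyl group and rejoins the route at 8.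

Further compounds
F1 | step 6 | 3-(dimethylamino)-2-[4-methoxy-3-(3-methylbut-2-en-1-yl)phenyl]-1-[2,4,6-tris(methoxymethoxy)phenyl]prop-2-en-1-one | CN(C)C=C(c1ccc(OC)c(CC=C(C)C)c1)C(=O)c1c(OCOC)cc(OCOC)cc1OCOC
F2 | step 4 | [4-methoxy-3-(3-methylbut-2-en-1-yl)phenyl]acetaldehyde | COc1ccc(CC=O)cc1CC=C(C)C
F3 | step 4 | 2-[4-methoxy-3-(3-methylbut-2-en-1-yl)phenyl]-1-[2,4,6-tris(methoxymethoxy)phenyl]ethan-1-ol (racemic) | COCOc1cc(OCOC)c(C(O)Cc2ccc(OC)c(CC=C(C)C)c2)c(OCOC)c1
F4 | step 3 | 2-(3-allyl-4-methoxyphenyl)-N-methoxy-N-methylacetamide | COc1ccc(CC(=O)N(C)OC)cc1CC=C
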